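The runs were computed for an exercise.

The ratio I followed was that of the catalyst's burst of isomer of the product A to the target standing beside it.

in all of them: starting material 0.013 M; free catalyst 0.65 mM
- north-west: the very flask that is asked about, followed so far
- flask: time 40 min

north-west run (percent of the starting material charged)

| time / min | isomer of the product A / % | target / % |
|---|---|---|
| 1.33 | 11.6 | 31.7 |
| 4.00 | 24.0 | 38.3 |
| 8.00 | 35.2 | 35.1 |
| 12.0 | 39.5 | 35.2 |
| 15.0 | 44.0 | 33.0 |

(each reading ± 1 percentage point)

- candidate steps: isomer of the product A + free catalyst <-> isomer of the product B + free catalyst; free catalyst -> spent catalyst; isomer of the product B + free catalyst <-> starting material + free catalyst; target <-> isomer of the product A; starting material <-> target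

- share of isomer of the product A in isomer of the product A plus target at 4.0 s
- share of isomer of the product A in isomer of the product A plus target at 1.5 min
- share of isomer of the product A in isomer of the product A plus target at 40 min
- which of isomer of the product A and target there is more of at 40 min

Between the first two readings of the north-west run, isomer of the product A gained 0.133 /min per unit of target, net of any flow back. Taking target at its first reading from the start, a generous figure, left a burst (burst kinetics) I = 6.01% not fed by target. So I read the burst ratio β, I divided by the first target reading, as 0.189. Target's mean early rate gave 1.59% by 4.0 s, so if the burst were over by then, I expected a share near 79.1%.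

The forecast differed, with 2%, 28% and 63%, and isomer of the product A ahead at 40 min: “A is a second-generation product”.

The flask gave 49.6%, 25.9% and 56.5%, with isomer of the product A ahead at 42.7% against 32.9%.

    isomer of the product A + free catalyst ⇌ isomer of the product B + free catalyst, rate k1*[free catalyst]*[isomer of the product A] forward; the back reaction follows from the equilibrium constant (K = 0.330, k = 420 /M/s)
    free catalyst → spent catalyst (k = 0.160 /s)
    isomer of the product B + free catalyst ⇌ starting material + free catalyst, rate k3*[free catalyst]*[isomer of the product B] forward; the back reaction follows from the equilibrium constant (k = 46.0 /M/s)
    target ⇌ isomer of the product A (K = 1.30, k = 0.00350 /s)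
    starting material ⇌ target (K = 1.60, k = 0.00820 /s)

Part of the reason for the early share in the flask is the catalysed route: with the falling back of isomer of the product B to isomer of the product A struck out, the share at 4.0 s went from 49.6% to 0.572%. The late share is a different matter: with the path from target to isomer of the product A taken away, both ways, the share at 40 min went from 56.5% to 11.7%. At 1.5 min the flask's ratio of isomer of the product A to target was 0.350, and I counted 0.189 of it as burst. A neighbour flask held 1.6 × 10⁻⁴ M of free catalyst, a quarter of this flask's charge. Scaling the burst with that charge gave a ratio of 0.208, a share of 17.2%, and the neighbour flask gave 17.1% at 1.5 min.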